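**Assumption:** the target is a flat, achiral indole with no stereocentre, so there is no enantiomer to select. Compound 1 is bought as a catalogue building block.

## Retrosynthetic overview
1. Target 6 ⇒ 4,7-dibromo-2-chloroindole 5. The C3–Br bond is made last by electrophilic bromination, in the same pot as the ring closure.
2. Key disconnection N1–C2: 5 ⇒ chloroethynylaniline 4 ⇒ gem-dichlorovinylaniline 3. One chlorine is lost as HCl and the other stays as C2–Cl.
3. 3 ⇒ aminoaldehyde 2. The C2 carbon comes from a dichloromethylene Wittig reagent.
4. 2 ⇒ fluoroaldehyde 1 + NH3, forming the aryl C7a–N bond by SNAr.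
5. The dibrominated benzene ring is bought. Only the pyrrole ring is built, and it is formed last.

## Route

**Step 1**
Reactants: 1 3,6-dibromo-2-fluorobenzaldehyde
Product: 2 2-amino-3,6-dibromobenzaldehyde
Conditions: 28% aq NH3 (10 equiv), DMSO, 70 °C, sealed tube, N2; mildly acidic aqueous work-up
Reagents that add atoms: ammonia, N
Why: This is a nucleophilic aromatic substitution (SNAr, addition–elimination) in which the ortho formyl group stabilises the Meisenheimer adduct and fluoride leaves far faster than the C6 bromide, so only C2–F is exchanged for NH2, and no stereocentre is formed.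

**Step 2**
Reactants: 2 2-amino-3,6-dibromobenzaldehyde
Product: 3 3,6-dibromo-2-(2,2-dichloroethenyl)aniline
Conditions: BrCCl3 (2 equiv), PPh3 (4 equiv), MeCN, 0 °C to rt
Reagents that add atoms: bromotrichloromethane, ClC(Cl)(Cl)Br
Why: This is a Ramirez-type Wittig gem-dichloro-olefination in which PPh3 and BrCCl3 give Ph3P=CCl2, which olefinates the aldehyde under neutral conditions that spare the aryl bromides and the hindered, electron-poor NH2.

**Step 3**
Reactants: 3 3,6-dibromo-2-(2,2-dichloroethenyl)aniline
Product: 6 3,4,7-tribromo-2-chloro-1H-indole, via 3,6-dibromo-2-(chloroethynyl)aniline 4 (not isolated), via 4,7-dibromo-2-chloro-1H-indole 5 (not isolated)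
Conditions: KOtBu (3 equiv), NMP, 0 °C to rt; then AcOH (2.2 equiv), NBS (1.0 equiv), 0 °C, dark
Reagents that add atoms: N-bromosuccinimide, O=C1CCC(=O)N1Br
Why: Proposed new method: KOtBu removes HCl from ArCH=CCl2 by anti-E2 elimination to give chloroalkyne 4, whose potassium anilide (N–H acidified by two bromines and the alkynyl group) adds 5-endo-dig to the chlorine-bearing alkyne carbon, the only ring size the geometry allows, forming N1–C2; the C3 vinyl anion cannot expel chloride (that would need a 2,3-indolyne) and is protonated by tBuOH, so C2–Cl is kept, and after buffering with AcOH the labile 5 is brominated by NBS at C3, its most nucleophilic site, before it can decompose; the closest known reaction types are the Cs2CO3- or n-Bu4NF-promoted cyclisation of N-sulfonyl-2-(2,2-dibromovinyl)anilines to 2-bromoindoles and the KOtBu/NMP cyclisation of free 2-alkynylanilines, neither shown for unprotected gem-dichlorovinylanilines with retention of the C–Cl bond and telescoped C3-halogenation.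

## Compound list
1 | 3,6-dibromo-2-fluorobenzaldehyde | O=Cc1c(F)c(Br)ccc1Br | starting material
2 | 2-amino-3,6-dibromobenzaldehyde | O=Cc1c(N)c(Br)ccc1Br | intermediate
3 | 3,6-dibromo-2-(2,2-dichloroethenyl)aniline | Nc1c(Br)ccc(Br)c1C=C(Cl)Cl | intermediate
4 | 3,6-dibromo-2-(chloroethynyl)aniline | Nc1c(Br)ccc(Br)c1C#CCl | intermediate
5 | 4,7-dibromo-2-chloro-1H-indole | Clc1cc2c(Br)ccc(Br)c2[nH]1 | intermediate
6 | 3,4,7-tribromo-2-chloro-1H-indole | Clc1[nH]c2c(Br)ccc(Br)c2c1Br | target

## Step count
- Total step count: 3
- Longest linear sequence: 3

## Steps most likely to fail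

**Step 3 (the proposed new step).**
- Risks: tert-butoxide may add to the chloroalkyne, halophilic attack may occur at chlorine, or the weakly nucleophilic anilide may stall at 4.
- The fallback uses known chemistry and sets out from 3. Warming 3 in 90% H2SO4 hydrolyses the 1,1-dichloroalkene to the acyl oxidation level. On dilution the ortho amine closes the lactam to give 4,7-dibromoindolin-2-one F3.
- Heating F3 with POCl3 and N,N-dimethylaniline in toluene is the classical oxindole-to-2-chloroindole conversion. It brings the route back at 5, which is brominated at once with NBS to give 6.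

**Step 1.**
- Risks: ammonia can condense with the aldehyde, and the amino product can combine with a second aldehyde to give dihydroquinazoline-type by-products.
- The fallback sets out from 1. NaN3 in DMSO at 45 °C cannot form imines and displaces fluoride to give 2-azido-3,6-dibromobenzaldehyde F1.
- F1 is kept below 60 °C and reduced with SnCl2·2H2O in EtOH at rt. This spares the aldehyde and the aryl bromides and comes back to the route at 2.

**Step 2.**
- Risks: the aldehyde is flanked on both sides and deactivated as a vinylogous amide, and the halophosphonium by-product may bind the NH2 as an aminophosphonium salt.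
- The fallback sets out from 2 and avoids phosphines. Dimethyl (1-diazo-2-oxopropyl)phosphonate with K2CO3 in MeOH (Ohira–Bestmann homologation) gives 3,6-dibromo-2-ethynylaniline F2.
- F2 is C-chlorinated with CCl4, K2CO3 and catalytic n-Bu4NF. This comes back to the route at 4, now isolated, which enters the cyclisation and bromination part of step 3 with 2 equiv of KOtBu.

## Further compounds
F1 | step 1 | 2-azido-3,6-dibromobenzaldehyde | [N-]=[N+]=Nc1c(Br)ccc(Br)c1C=O
F2 | step 2 | 3,6-dibromo-2-ethynylaniline | Nc1c(Br)ccc(Br)c1C#C
F3 | step 3 | 4,7-dibromoindolin-2-one | O=C1Cc2c(Br)ccc(Br)c2N1
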